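**Retrosynthetic overview**
- Target 16 comes from keto acetate 15 by hydrogenolysis of two benzyl ethers; 15 comes from the 3-aryl-2-methylbenzofuran 13 by oxidative cleavage of the furan C2=C3 bond.
- Feature the plan rests on: the acetate oxygen on C6' of ring B, the acetyl carbonyl carbon and the benzophenone carbonyl carbon are O1, C2 and C3 of a 2-methylbenzofuran fused to ring B. One C=C cleavage therefore reveals both the aryl acetate and the diaryl ketone and tells the two ring B oxygens apart.
- 13 comes from ring B alkynylphenol 7 and ring A iodide 12 by an arylative oxypalladation annulation, which forms O1–C2 and C3–C2(ring A) and closes the furan, the only ring made in the route.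
- 7 comes from orcinol 1 by C2 iodination, mono-benzylation, acetylation, Sonogashira coupling with propyne 5 and deacetylation.
- 12 comes from 2-iodo-3-methoxybenzoic acid 8, with the iodine already in place, by esterification, sterically directed C–H borylation/oxidation at C5 and benzylation.

Key step: step 9

Assumption: ring A is numbered from the ester carbon (C1; ketone on C2, OMe on C3, OH on C5) and ring B carries primes (ketone on C1', OH on C2', methyl on C4', acetate on C6'); the target has no stereocentre; 2-iodo-3-methoxybenzoic acid and propyne (as a THF solution) are taken as purchasable.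

**Route**

Step 1
Reactants: 1 orcinol (5-methylbenzene-1,3-diol)
Product: 2 2-iodo-5-methylbenzene-1,3-diol
Conditions: I2 (1.05 equiv), NaHCO3, THF/H2O, 0 °C to rt
Reagents that add atoms: iodine, II
Why: Electrophilic aromatic iodination of the resorcinol in aqueous bicarbonate, conditions known to place iodine on the carbon between the two hydroxyls of resorcinols (here C2), the carbon that later carries the alkyne.

Step 2
Reactants: 2 2-iodo-5-methylbenzene-1,3-diol
Product: 3 3-(benzyloxy)-2-iodo-5-methylphenol
Conditions: BnBr (0.9 equiv), K2CO3, acetone, 50 °C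
Reagents that add atoms: benzyl bromide, BrCc1ccccc1
Why: Williamson ether synthesis on a symmetric diol with a slight deficit of benzyl bromide, so either hydroxyl gives the same mono-ether, and the more polar unreacted diol (recycled) and the less polar bis-ether should separate easily by chromatography.

Step 3
Reactants: 3 3-(benzyloxy)-2-iodo-5-methylphenol
Product: 4 3-(benzyloxy)-2-iodo-5-methylphenyl acetate
Conditions: Ac2O, pyridine, DMAP (cat.), CH2Cl2, 0 °C to rt
Reagents that add atoms: acetic anhydride, CC(=O)OC(C)=O
Why: DMAP-catalysed O-acylation masks the remaining phenol so that the alkynylation in step 4 cannot run on to a cyclised benzofuran.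

Step 4
Reactants: 4 3-(benzyloxy)-2-iodo-5-methylphenyl acetate; 5 propyne
Product: 6 3-(benzyloxy)-5-methyl-2-(prop-1-yn-1-yl)phenyl acetate
Conditions: propyne (3 equiv, THF solution), Pd(PPh3)2Cl2 (3 mol%), CuI (5 mol%), Et3N, DMF, sealed tube, rt to 45 °C
Reagents that add atoms: none
Why: Sonogashira coupling of an aryl iodide with a terminal alkyne, which should proceed even between two ortho oxygens, while the acetate prevents metal-mediated attack of the phenol on the new alkyne.

Step 5
Reactants: 6 3-(benzyloxy)-5-methyl-2-(prop-1-yn-1-yl)phenyl acetate
Product: 7 3-(benzyloxy)-5-methyl-2-(prop-1-yn-1-yl)phenol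
Conditions: K2CO3 (0.3 equiv), MeOH/THF, 0 °C, then aq. NH4Cl
Reagents that add atoms: none
Why: Base-catalysed methanolysis (transesterification) of the aryl acetate at low temperature frees the phenol, whereas metal-free 5-endo cyclisation onto the alkyne needs heat or a stronger base.

Step 6
Reactants: 8 2-iodo-3-methoxybenzoic acid
Product: 9 methyl 2-iodo-3-methoxybenzoate
Conditions: MeI, K2CO3, DMF, rt
Reagents that add atoms: iodomethane, CI
Why: SN2 O-alkylation of the carboxylate (esterification) leaves the aryl iodide untouched.

Step 7
Reactants: 9 methyl 2-iodo-3-methoxybenzoate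
Product: 11 methyl 5-hydroxy-2-iodo-3-methoxybenzoate, via aryl pinacol boronate 10 (not isolated)
Conditions: HBpin (1.5 equiv), [Ir(OMe)(cod)]2 (1.5 mol%), 4,4'-di-tert-butyl-2,2'-bipyridine (3 mol%), THF, 60 °C; evaporate; then NaBO3·4H2O, THF/H2O, rt
Reagents that add atoms: pinacolborane (boron of intermediate 10), CC1(C)OBOC1(C)C; sodium perborate (the phenol oxygen), [Na+].[Na+].O[B-]1(O)OO[B-](O)(O)OO1
Why: Sterically controlled iridium-catalysed C–H borylation should take the only ring position with no ortho substituent (C5, meta to both OMe and CO2Me) and tolerate the shielded C–I bond, and perborate oxidation of the C–B bond then gives the phenol, so the oxygen pattern of ring A is set without any regiochemical choice in an electrophilic halogenation.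

Step 8
Reactants: 11 methyl 5-hydroxy-2-iodo-3-methoxybenzoate
Product: 12 methyl 5-(benzyloxy)-2-iodo-3-methoxybenzoate
Conditions: BnBr, K2CO3, DMF, rt
Reagents that add atoms: benzyl bromide, BrCc1ccccc1
Why: Williamson ether synthesis on the single free phenol; ester and aryl iodide are inert to carbonate at room temperature.

Step 9
Reactants: 7 3-(benzyloxy)-5-methyl-2-(prop-1-yn-1-yl)phenol; 12 methyl 5-(benzyloxy)-2-iodo-3-methoxybenzoate
Product: 13 methyl 5-(benzyloxy)-2-[4-(benzyloxy)-2,6-dimethyl-1-benzofuran-3-yl]-3-methoxybenzoate
Conditions: Pd(PPh3)4 (10 mol%), K2CO3 (3 equiv), MeCN, 70 °C; 12 (1.5 equiv) in the flask, 7 added slowly by syringe pump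
Reagents that add atoms: none
Why: Zerovalent palladium inserts into the C–I bond of 12 (helped by the ortho ester), the arylpalladium iodide of divalent palladium binds the alkyne of 7, and the phenoxide formed by carbonate attacks the methyl-bearing alkyne carbon anti to palladium, which forms the O1–C2 bond and leaves a 3-benzofuranyl(aryl)palladium species that reductively eliminates to form the C3–C2(ring A) bond. The closest known reaction type is the Cacchi-type arylative cyclisation of ortho-alkynylphenols with aryl iodides to 2,3-disubstituted benzofurans. The furan closes in the 5-endo-dig mode, the only one open to the phenoxide because the alkyne sits directly on the ring. No stereocentre is created; 13 has a hindered biaryl axis and should form as a racemate, which does not matter because the axis is lost in step 10. The selectivity needed is arylative closure over proton-terminated cycloisomerisation to the 3-unsubstituted benzofuran, and it is secured by the readily inserted iodide used in excess, the weak heterogeneous base and the slow addition of 7, so that arylpalladium is always in excess over phenoxide.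

Step 10
Reactants: 13 methyl 5-(benzyloxy)-2-[4-(benzyloxy)-2,6-dimethyl-1-benzofuran-3-yl]-3-methoxybenzoate
Product: 15 methyl 2-[2-(acetyloxy)-6-(benzyloxy)-4-methylbenzoyl]-5-(benzyloxy)-3-methoxybenzoate, via secondary ozonide 14 (not isolated)
Conditions: O3 (to the Sudan Red 7B end point), CH2Cl2, −78 °C; then Me2S, −78 °C to rt
Reagents that add atoms: ozone, [O-][O+]=O
Why: Ozonolysis (1,3-dipolar cycloaddition, cycloreversion and recombination to the secondary ozonide) should attack the enol-ether C2=C3 bond of the furan far faster than the alkoxyarenes, and reduction with Me2S turns C3 into the diaryl ketone and C2 with its methyl group into the acetate on the ring B oxygen.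

Step 11
Reactants: 15 methyl 2-[2-(acetyloxy)-6-(benzyloxy)-4-methylbenzoyl]-5-(benzyloxy)-3-methoxybenzoate
Product: 16 Penibenzophenone C (methyl 2-[2-(acetyloxy)-6-hydroxy-4-methylbenzoyl]-5-hydroxy-3-methoxybenzoate)
Conditions: H2 (1 atm), 10% Pd/C, EtOAc, rt, stopped when both benzyl ethers are gone
Reagents that add atoms: none
Why: Heterogeneous hydrogenolysis of the two aryl benzyl ethers under neutral conditions should spare the aryl acetate and methyl ester, the diaryl ketone flanked by four ortho substituents should be too hindered to hydrogenate at a comparable rate, and acetyl migration between the two ring B oxygens would be degenerate.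

**Compound list**
1 | orcinol (5-methylbenzene-1,3-diol) | Cc1cc(O)cc(O)c1 | starting material
2 | 2-iodo-5-methylbenzene-1,3-diol | Cc1cc(O)c(I)c(O)c1 | intermediate
3 | 3-(benzyloxy)-2-iodo-5-methylphenol | Cc1cc(O)c(I)c(OCc2ccccc2)c1 | intermediate
4 | 3-(benzyloxy)-2-iodo-5-methylphenyl acetate | CC(=O)Oc1cc(C)cc(OCc2ccccc2)c1I | intermediate
5 | propyne | CC#C | starting material
6 | 3-(benzyloxy)-5-methyl-2-(prop-1-yn-1-yl)phenyl acetate | CC#Cc1c(OC(C)=O)cc(C)cc1OCc1ccccc1 | intermediate
7 | 3-(benzyloxy)-5-methyl-2-(prop-1-yn-1-yl)phenol | CC#Cc1c(O)cc(C)cc1OCc1ccccc1 | intermediate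
8 | 2-iodo-3-methoxybenzoic acid | COc1cccc(C(=O)O)c1I | starting material
9 | methyl 2-iodo-3-methoxybenzoate | COC(=O)c1cccc(OC)c1I | intermediate
10 | methyl 2-iodo-3-methoxy-5-(4,4,5,5-tetramethyl-1,3,2-dioxaborolan-2-yl)benzoate | COC(=O)c1cc(B2OC(C)(C)C(C)(C)O2)cc(OC)c1I | intermediate
11 | methyl 5-hydroxy-2-iodo-3-methoxybenzoate | COC(=O)c1cc(O)cc(OC)c1I | intermediate
12 | methyl 5-(benzyloxy)-2-iodo-3-methoxybenzoate | COC(=O)c1cc(OCc2ccccc2)cc(OC)c1I | intermediate
13 | methyl 5-(benzyloxy)-2-[4-(benzyloxy)-2,6-dimethyl-1-benzofuran-3-yl]-3-methoxybenzoate (racemic about the biaryl axis) | COC(=O)c1cc(OCc2ccccc2)cc(OC)c1-c1c(C)oc2cc(C)cc(OCc3ccccc3)c12 | intermediate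
14 | secondary ozonide of 13 (1,2,4-trioxolane spanning the former furan C2 and C3; racemic, the two bridgehead carbons can only be joined in one relative sense) | CC12OOC(O1)(c3c(O2)cc(C)cc3OCc3ccccc3)c3c(OC)cc(OCc4ccccc4)cc3C(=O)OC | intermediate
15 | methyl 2-[2-(acetyloxy)-6-(benzyloxy)-4-methylbenzoyl]-5-(benzyloxy)-3-methoxybenzoate | COC(=O)c1cc(OCc2ccccc2)cc(OC)c1C(=O)c1c(OCc2ccccc2)cc(C)cc1OC(C)=O | intermediate
16 | Penibenzophenone C (methyl 2-[2-(acetyloxy)-6-hydroxy-4-methylbenzoyl]-5-hydroxy-3-methoxybenzoate) | COC(=O)c1cc(O)cc(OC)c1C(=O)c1c(O)cc(C)cc1OC(C)=O | target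

**Step count**
Total: 11 steps. Longest linear sequence: 8 steps (steps 1–5, 9, 10, 11); the ring A branch (steps 6–8) joins at step 9.

**Steps most likely to fail**

Step 9. Reductive elimination from the crowded 3-benzofuranyl(aryl)palladium intermediate may be too slow, so that protonation of the vinylpalladium species or plain cycloisomerisation of the phenoxide takes over. Carbopalladation of the alkyne by the arylpalladium followed by capture by the ester oxygen (an isocoumarin-type annulation) could also compete. The fallback separates ring closure from biaryl bond formation. It sets out from 7 and 12. Iodocyclisation of 7 (I2, NaHCO3, MeCN, rt) should give 4-(benzyloxy)-3-iodo-2,6-dimethyl-1-benzofuran F1. Zinc insertion into 12 (Zn dust, LiCl, THF, 40–50 °C), assisted by the ortho ester, should give [4-(benzyloxy)-2-methoxy-6-(methoxycarbonyl)phenyl]zinc iodide F2. Negishi coupling of F1 with F2 (Pd2(dba)3, RuPhos, THF, 65 °C), a catalyst system suited to biaryls with four ortho substituents, comes back to the route at 13.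

Step 10. Ozone may go on to oxidise the electron-rich alkoxyarenes or the benzylic C–H bonds of the ethers once the furan is consumed, or the ozonide may be reduced incompletely. The fallback replaces the dipolar oxidant by a [2+2] photooxygenation and sets out from 13. Singlet oxygen (O2, tetraphenylporphyrin, visible light, CH2Cl2, −78 °C) should add to the enol-ether double bond to give the 1,2-dioxetane fused across the former furan C2–C3 bond F3. On warming to room temperature this should cyclorevert to the ketone and the acetate, which comes back to the route at 15 with no reductant.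

Step 11. The diaryl ketone may be hydrogenated before the second benzyl ether is cleaved, or the acetate may be lost by solvolysis on prolonged reaction. The fallback replaces hydrogenolysis by Lewis-acid debenzylation and sets out from 15. BCl3 with pentamethylbenzene as benzyl cation scavenger (CH2Cl2, −78 °C, short reaction time) should cleave the aryl benzyl ethers before the chelated aryl methyl ether or the acetate react, and comes back to the route at 16.

**Further compounds**
F1 | step 9 | 4-(benzyloxy)-3-iodo-2,6-dimethyl-1-benzofuran | Cc1oc2cc(C)cc(OCc3ccccc3)c2c1I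
F2 | step 9 | [4-(benzyloxy)-2-methoxy-6-(methoxycarbonyl)phenyl]zinc iodide | COC(=O)c1cc(OCc2ccccc2)cc(OC)c1[Zn]I
F3 | step 10 | 1,2-dioxetane of 13, methyl 5-(benzyloxy)-2-[7-(benzyloxy)-2a,5-dimethyl-2aH-[1,2]dioxeto[3,4-b][1]benzofuran-7b-yl]-3-methoxybenzoate (racemic, cis ring fusion) | CC12OOC1(c1c(OC)cc(OCc3ccccc3)cc1C(=O)OC)c1c(OCc3ccccc3)cc(C)cc1O2
F0 | step 11 | none | none
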